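(Its constants were drawn at random within sensible limits; the result is computed.)

Which of these three flasks, alike but for temperature, ends with the most product, and how much does each hold?

    substrate + free catalyst → spent catalyst (k1 = 1.36 M⁻¹ min⁻¹, Ea1 = 61.0 kJ mol⁻¹)
    substrate + free catalyst → free catalyst + product (k2 = 109 M⁻¹ min⁻¹, Ea2 = 55.0 kJ mol⁻¹)
    (constants at 25 °C)

| flask | substrate | free catalyst | temperature | time |
|---|---|---|---|---|
| grey | 20 mM | 0.20 mM | 65 °C | 5.0 h |
| violet | 20 mM | 0.20 mM | 45 °C | 5.0 h |
| ochre | 20 mM | 0.20 mM | 25 °C | 5.0 h |

1. which flask leads in amount of product, in percent of the substrate charged ("all alike" within 1.5 percentage points) (grey / violet / ochre / all alike)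
2. how much product is there at the end, in percent of the substrate charged: grey
3. how much product is there at the end, in percent of the substrate charged: violet
4. how much product is there at the end, in percent of the substrate charged: ochre

- the constants hold at 25 °C; other temperatures follow from the activation energies

Each meeting of substrate with free catalyst either makes product or loses the catalyst. Both rates carry the same factor [substrate][free catalyst], so their quotient contains neither that factor nor time, and it integrates at once: [product] equals r times the free catalyst lost. Here r, the turnover number, is the product constant over the loss constant, 80.1 in ochre. The quantity I carry is the ceiling, r times the catalyst charged, which in ochre is 16.0 mM, or 80.0% of the substrate.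

The loss step has the higher activation energy, so r falls on warming, to 68.8 in violet and 60.2 in grey. Ochre would consume 16.2 mM of substrate in reaching its ceiling, less than the 20 mM charged, so the charge of substrate allows that ceiling in ochre.

Is the ceiling reached in time? Putting the balance into the loss rate and integrating gives a decay whose exponent is the loss constant times the substrate finally left times the time. At its ceiling ochre would have 3.77 mM of substrate left, so its exponent is 1.54, which at the time allowed leaves 0.00980 mM of free catalyst and gives 76.2%. Violet's exponent is 11.6 and grey's 58.2, both larger, so I put those flasks at their ceilings, 68.8% and 60.2%. I commit to ochre.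

The forecast names ochre, with 60.2% for grey, 68.8% for violet and 76.2% for ochre, holding of the warm flasks that “the catalyst dies completely within 5 h”.

The simulation gives 60.2% for grey, 68.8% for violet and 76.2% for ochre, so ochre leads.

Ochre still holds 4.90% of its free catalyst at 5.00 h, and at 50.0 h its product stands at 80.1%, beside the ceiling of 80.0%. A neighbour of ochre is charged with 80 mM of substrate at the same temperature, so r and the ceiling of 16.0 mM stay, which is 20.0% of its larger charge. Its exponent is 26.0, larger than ochre's, so I expect it at its ceiling. At 5.00 h that neighbour holds 0% free catalyst, 79.7% substrate and 20.0% product.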